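**Plan**
- **Locants:** the oxolane ring is O1, C2 (dienyl), C3 (OH), C4, C5 (CH3). The diene is C1'–C4', counted from C2. The isocoumarin keeps its own numbers (C1, O2, C3, C4 ...).
- **Cuts:** O1–C2 is cut first and read with allylic transposition, so the target becomes the anhydro form of an acyclic 1,4-dien-3-ol (OH on C2'). Next come C1'–C2' (alkenylzinc + enal), C3'=C4' (Wittig), O2–C1 and C3–C4 of the pyranone ring (toluate acylation, enol lactonisation), and C2–C3 of the diol piece (ynone).
- **Enabling feature:** C2 is the only stereocentre whose C–O bond is dienylic. C2–O1 is conjugated through C1'=C2'–C3'=C4' with C3=C4 of the pyranone ring, so it can be made, broken and remade through one delocalised cation. The wanted 2,3-trans-2,5-cis oxolane is the more stable C2 epimer.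
- **Forward order:** the benzene ring is bought, the pyranone ring is closed in step 4, the chain is joined in step 11, and the oxolane ring is closed last in step 12.
- **Stereochemistry:** C5 comes from methyl (R)-3-hydroxybutanoate, C3 from a 1,3-syn reduction directed by C5, and C2 from the stereoconvergent ring closure. C2' is deliberately left uncontrolled, and the E,E-diene is fixed in the same event.

Key step: step 12

Remark on the chemistry: the bis-allylic carbinol centre C2' is formed without control and both epimers are carried on together, so the SMILES of these compounds leave it undefined. All starting materials are taken to be catalogue chemicals.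

**Step 1**
Reactants: 1 methyl 2,4-dihydroxy-6-methylbenzoate (methyl orsellinate)
Product: 2 methyl 3-chloro-4,6-dihydroxy-2-methylbenzoate
Conditions: SO2Cl2 (1.0 equiv), Et2O, 0 °C to rt
Reagents that add atoms: sulfuryl chloride, O=S(=O)(Cl)Cl
Why: Electrophilic aromatic chlorination of the β-resorcylate should go to the ring carbon para to the hydrogen-bonded ortho-hydroxyl and next to the methyl group, while one equivalent of reagent at low temperature limits attack between the two hydroxyls and dichlorination.

**Step 2**
Reactants: 2 methyl 3-chloro-4,6-dihydroxy-2-methylbenzoate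
Product: 3 methyl 3-chloro-4,6-bis(methoxymethoxy)-2-methylbenzoate
Conditions: NaH (2.3 equiv), MOMCl (2.3 equiv), DMF, 0 °C to rt
Reagents that add atoms: chloromethyl methyl ether, COCCl
Why: Williamson-type O-alkylation of both phenoxides gives acetal ethers that tolerate the amide base of step 3 and fall off in the acid of step 4.

**Step 3**
Reactants: 3 methyl 3-chloro-4,6-bis(methoxymethoxy)-2-methylbenzoate, 4 methyl 2,2-dimethoxyacetate
Product: 6 methyl 3-chloro-2-(3,3-dimethoxy-2-oxopropyl)-4,6-bis(methoxymethoxy)benzoate, via benzylic lithium species 5 (not isolated)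
Conditions: LiN(iPr)2 (2.1 equiv), THF, −78 °C; 4, −78 °C; aq NH4Cl
Reagents that add atoms: none
Why: Lateral lithiation of the ortho-toluate (anion stabilised as an ester-conjugated enolate) followed by Claisen-type acylation with the α,α-dialkoxy ester should stop at the ketone, because the product is deprotonated at once by the second equivalent of base.

**Step 4**
Reactants: 6 methyl 3-chloro-2-(3,3-dimethoxy-2-oxopropyl)-4,6-bis(methoxymethoxy)benzoate
Product: 8 5-chloro-6,8-dihydroxy-1-oxo-1H-isochromene-3-carbaldehyde, via dimethyl acetal 7 (not isolated)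
Conditions: TFA–CH2Cl2 (1:1), rt; then H2O, 40 °C
Reagents that add atoms: water, O
Why: Acid removes both MOM acetals, the enol of the benzylic ketone attacks the neighbouring ester (6-exo-trig enol lactonisation, the usual fate of 2-(2-oxoalkyl)benzoates) to close the pyranone ring, and the acetal, now on an electron-rich vinylic carbon, is hydrolysed to the aldehyde when water is added.

**Step 5**
Reactants: 8 5-chloro-6,8-dihydroxy-1-oxo-1H-isochromene-3-carbaldehyde
Product: 9 5-chloro-1-oxo-6,8-bis(triisopropylsilyloxy)-1H-isochromene-3-carbaldehyde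
Conditions: TIPSOTf (2.5 equiv), 2,6-lutidine, CH2Cl2, 0 °C to rt
Reagents that add atoms: triisopropylsilyl trifluoromethanesulfonate, CC(C)[Si](C(C)C)(C(C)C)OS(=O)(=O)C(F)(F)F
Why: Silylation with the reactive triflate (needed for the hydrogen-bonded C8–OH) masks the acidic and nucleophilic phenols for steps 6, 11 and 12 with groups that survive mild acid and leave with fluoride.

**Step 6**
Reactants: 9 5-chloro-1-oxo-6,8-bis(triisopropylsilyloxy)-1H-isochromene-3-carbaldehyde, 10 (triphenylphosphoranylidene)acetaldehyde
Product: 11 (E)-3-[5-chloro-1-oxo-6,8-bis(triisopropylsilyloxy)-1H-isochromen-3-yl]prop-2-enal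
Conditions: 10 (1.1 equiv), toluene, 60 °C
Reagents that add atoms: none
Why: Wittig olefination with the stabilised formyl ylide gives the E-enal, and the starting heteroaryl aldehyde is more electrophilic than the vinylogous product, which limits double homologation.

**Step 7**
Reactants: 12 methyl (R)-3-hydroxybutanoate
Product: 13 (R)-3-hydroxy-N-methoxy-N-methylbutanamide
Conditions: MeNH(OMe)·HCl, iPrMgCl, THF, −20 to 0 °C
Reagents that add atoms: N,O-dimethylhydroxylamine hydrochloride, CNOC.Cl
Why: Aminolysis of the ester by the magnesium amide of N,O-dimethylhydroxylamine (Weinreb amide formation) proceeds with the hydroxyl present as its alkoxide and does not touch the stereocentre.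

**Step 8**
Reactants: 13 (R)-3-hydroxy-N-methoxy-N-methylbutanamide, 14 ethynylmagnesium bromide
Product: 15 (R)-5-hydroxyhex-1-yn-3-one
Conditions: 14 (3 equiv), THF, 0 °C; inverse quench into cold aq NaHSO4
Reagents that add atoms: none
Why: In this Weinreb ketone synthesis the alkynyl Grignard reagent first deprotonates the hydroxyl and then adds once to give a chelated tetrahedral intermediate, which collapses only on the cold acidic quench, and that quench also keeps the liberated amine from adding to the ynone.

**Step 9**
Reactants: 15 (R)-5-hydroxyhex-1-yn-3-one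
Product: 17 (2R,4R)-hex-5-yne-2,4-diol, via boron chelate 16 (not isolated)
Conditions: Et2BOMe (1.1 equiv), THF–MeOH (4:1), −78 °C; NaBH4; AcOH quench, co-evaporation with MeOH
Reagents that add atoms: none
Why: In this Narasaka–Prasad reduction the boron chelate 16 holds hydroxyl and ketone in a six-membered half-chair with the methyl group equatorial and external hydride attacks axially, which sets the future C3 as (R), 1,3-syn to C5.

**Step 10**
Reactants: 17 (2R,4R)-hex-5-yne-2,4-diol
Product: 18 (3R,5R)-3,5-bis(trimethylsilyloxy)hex-1-yne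
Conditions: TMSCl (2.4 equiv), imidazole, CH2Cl2, 0 °C
Reagents that add atoms: chlorotrimethylsilane, C[Si](C)(C)Cl
Why: Routine silylation gives ethers that are inert to Cp2Zr(H)Cl and Me2Zn yet so labile that the work-up of step 11 removes them without a separate step.

**Step 11**
Reactants: 18 (3R,5R)-3,5-bis(trimethylsilyloxy)hex-1-yne, 11 (E)-3-[5-chloro-1-oxo-6,8-bis(triisopropylsilyloxy)-1H-isochromen-3-yl]prop-2-enal
Product: 22 5-chloro-3-[(1E,4E,6R,8R)-3,6,8-trihydroxynona-1,4-dien-1-yl]-6,8-bis(triisopropylsilyloxy)-1H-isochromen-1-one (both C2' epimers), via alkenyl-ZrCp2Cl species 19 (not isolated), via alkenyl(methyl)zinc 20 (not isolated), via bis-TMS carbinol 21 (not isolated)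
Conditions: Cp2Zr(H)Cl, CH2Cl2, rt; Me2Zn, toluene, −65 °C; 11, 0 °C; aq NH4Cl; then 10% aq citric acid–THF, 0 °C
Reagents that add atoms: none
Why: Syn hydrozirconation places the metal on the terminal carbon and fixes the E C2=C1' bond, zirconium-to-zinc exchange gives an alkenylzinc that adds 1,2 to the enal but not to the lactone or the silyl ethers (hydrozirconation–transmetalation–carbonyl addition), the new centre C2' is left uncontrolled on purpose, and the TMS ethers are hydrolysed in the mildly acidic work-up.

**Step 12**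
Reactants: 22 5-chloro-3-[(1E,4E,6R,8R)-3,6,8-trihydroxynona-1,4-dien-1-yl]-6,8-bis(triisopropylsilyloxy)-1H-isochromen-1-one (both C2' epimers)
Product: 25 5-chloro-3-{(1E,3E)-4-[(2S,3R,5R)-3-hydroxy-5-methyloxolan-2-yl]buta-1,3-dien-1-yl}-6,8-bis(triisopropylsilyloxy)-1H-isochromen-1-one, via pentadienyl cation 23 (not isolated), via oxolane 2-epimer 24 (not isolated)
Conditions: FeCl3·6H2O (5 mol %), CH2Cl2 (5 mM), 0 °C to rt, until the epimer ratio is constant
Reagents that add atoms: none
Why: The Lewis acid ionises only the doubly allylic C2'–OH, and both epimers of 22 give the same planar cation 23, delocalised over C2, C2' and C4' and further into C3=C4 of the pyranone ring, so the stereochemical mixture is erased before the ring forms. O5 then captures the C2 terminus in a 5-exo-trig closure of the oxolane ring while the π bonds settle as the E,E-diene conjugated with the isocoumarin, the closest known reaction type being the FeCl3- or Re2O7-catalysed dehydrative cyclisation of hydroxy allylic alcohols through allyl cations under thermodynamic control, used here in vinylogous form. The new stereocentre C2 is controlled by the fixed centres C3 and C5: attack on the face that places the dienyl group trans to C3–OH and cis to C5–CH3 avoids the eclipsed cis-vicinal contact in the envelope transition state and gives 25. Because C2–O1 of the products is itself dienylic, any 2-epimer 24 reionises to 23 and drains into 25, the more stable epimer, so kinetic and thermodynamic preference point the same way. The step needs site selectivity between two allylic hydroxyls and between several O-to-C pairings: C3–OH is only singly allylic and its cation would sit next to the C2' oxygen, so it ionises far more slowly and becomes merely homoallylic once the ring is closed, O5 cannot reach C2' or C4' without a trans double bond in a medium ring, and capture by O3 (epoxide at C2, dihydrofuran at C2' after E-to-Z rotation) is reversible and less conjugated. High dilution and the TIPS-masked phenols suppress intermolecular O- and C-alkylation, and C5 keeps its configuration because its oxygen acts only as the nucleophile.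

**Step 13**
Reactants: 25 5-chloro-3-{(1E,3E)-4-[(2S,3R,5R)-3-hydroxy-5-methyloxolan-2-yl]buta-1,3-dien-1-yl}-6,8-bis(triisopropylsilyloxy)-1H-isochromen-1-one
Product: 26 5-chloro-6,8-dihydroxy-3-{(1E,3E)-4-[(2S,3R,5R)-3-hydroxy-5-methyloxolan-2-yl]buta-1,3-dien-1-yl}-1H-isochromen-1-one (target)
Conditions: Bu4NF–AcOH (1:1, 2.5 equiv), THF, 0 °C
Reagents that add atoms: none
Why: Fluoride cleaves the two aryl silyl ethers (good phenoxide leaving groups) quickly, and the acetic acid buffer should keep the lactone, the dienyl ether and the three stereocentres untouched.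

**Compound list**
1 | methyl 2,4-dihydroxy-6-methylbenzoate | COC(=O)c1c(C)cc(O)cc1O | starting material
2 | methyl 3-chloro-4,6-dihydroxy-2-methylbenzoate | COC(=O)c1c(C)c(Cl)c(O)cc1O | intermediate
3 | methyl 3-chloro-4,6-bis(methoxymethoxy)-2-methylbenzoate | COC(=O)c1c(C)c(Cl)c(OCOC)cc1OCOC | intermediate
4 | methyl 2,2-dimethoxyacetate | COC(OC)C(=O)OC | starting material
5 | benzylic lithium species from 3 | COC(=O)c1c(C[Li])c(Cl)c(OCOC)cc1OCOC | intermediate
6 | methyl 3-chloro-2-(3,3-dimethoxy-2-oxopropyl)-4,6-bis(methoxymethoxy)benzoate | COC(=O)c1c(CC(=O)C(OC)OC)c(Cl)c(OCOC)cc1OCOC | intermediate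
7 | 5-chloro-3-(dimethoxymethyl)-6,8-dihydroxy-1H-isochromen-1-one | COC(OC)c1cc2c(Cl)c(O)cc(O)c2c(=O)o1 | intermediate
8 | 5-chloro-6,8-dihydroxy-1-oxo-1H-isochromene-3-carbaldehyde | O=Cc1cc2c(Cl)c(O)cc(O)c2c(=O)o1 | intermediate
9 | 5-chloro-1-oxo-6,8-bis(triisopropylsilyloxy)-1H-isochromene-3-carbaldehyde | O=Cc1cc2c(Cl)c(O[Si](C(C)C)(C(C)C)C(C)C)cc(O[Si](C(C)C)(C(C)C)C(C)C)c2c(=O)o1 | intermediate
10 | (triphenylphosphoranylidene)acetaldehyde | O=CC=P(c1ccccc1)(c1ccccc1)c1ccccc1 | starting material
11 | (E)-3-[5-chloro-1-oxo-6,8-bis(triisopropylsilyloxy)-1H-isochromen-3-yl]prop-2-enal | O=C/C=C/c1cc2c(Cl)c(O[Si](C(C)C)(C(C)C)C(C)C)cc(O[Si](C(C)C)(C(C)C)C(C)C)c2c(=O)o1 | intermediate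
12 | methyl (R)-3-hydroxybutanoate | C[C@@H](O)CC(=O)OC | starting material
13 | (R)-3-hydroxy-N-methoxy-N-methylbutanamide | C[C@@H](O)CC(=O)N(C)OC | intermediate
14 | ethynylmagnesium bromide | C#C[Mg]Br | starting material
15 | (R)-5-hydroxyhex-1-yn-3-one | C[C@@H](O)CC(=O)C#C | intermediate
16 | diethylborinate (boron chelate) of 15 | C[C@@H](OB(CC)CC)CC(=O)C#C | intermediate
17 | (2R,4R)-hex-5-yne-2,4-diol | C[C@@H](O)C[C@@H](O)C#C | intermediate
18 | (3R,5R)-3,5-bis(trimethylsilyloxy)hex-1-yne | C[C@@H](O[Si](C)(C)C)C[C@@H](O[Si](C)(C)C)C#C | intermediate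
19 | (E)-alkenyl-ZrCp2Cl species from 18 | C[C@@H](O[Si](C)(C)C)C[C@@H](O[Si](C)(C)C)/C=C/[Zr](Cl)(C1C=CC=C1)C1C=CC=C1 | intermediate
20 | (E)-alkenyl(methyl)zinc from 19 | C[C@@H](O[Si](C)(C)C)C[C@@H](O[Si](C)(C)C)/C=C/[Zn]C | intermediate
21 | bis(trimethylsilyl) ether of 22 (both C2' epimers) | C[C@@H](O[Si](C)(C)C)C[C@@H](O[Si](C)(C)C)/C=C/C(O)/C=C/c1cc2c(Cl)c(O[Si](C(C)C)(C(C)C)C(C)C)cc(O[Si](C(C)C)(C(C)C)C(C)C)c2c(=O)o1 | intermediate
22 | 5-chloro-3-[(1E,4E,6R,8R)-3,6,8-trihydroxynona-1,4-dien-1-yl]-6,8-bis(triisopropylsilyloxy)-1H-isochromen-1-one (both C2' epimers) | C[C@@H](O)C[C@@H](O)/C=C/C(O)/C=C/c1cc2c(Cl)c(O[Si](C(C)C)(C(C)C)C(C)C)cc(O[Si](C(C)C)(C(C)C)C(C)C)c2c(=O)o1 | intermediate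
23 | pentadienyl cation from 22 (drawn with the charge on C2) | C[C@@H](O)C[C@@H](O)[CH+]/C=C/C=C/c1cc2c(Cl)c(O[Si](C(C)C)(C(C)C)C(C)C)cc(O[Si](C(C)C)(C(C)C)C(C)C)c2c(=O)o1 | intermediate
24 | (2R,3R,5R)-oxolane, the 2-epimer of 25 | C[C@@H]1C[C@@H](O)[C@@H](/C=C/C=C/c2cc3c(Cl)c(O[Si](C(C)C)(C(C)C)C(C)C)cc(O[Si](C(C)C)(C(C)C)C(C)C)c3c(=O)o2)O1 | intermediate
25 | 5-chloro-3-{(1E,3E)-4-[(2S,3R,5R)-3-hydroxy-5-methyloxolan-2-yl]buta-1,3-dien-1-yl}-6,8-bis(triisopropylsilyloxy)-1H-isochromen-1-one | C[C@@H]1C[C@@H](O)[C@H](/C=C/C=C/c2cc3c(Cl)c(O[Si](C(C)C)(C(C)C)C(C)C)cc(O[Si](C(C)C)(C(C)C)C(C)C)c3c(=O)o2)O1 | intermediate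
26 | 5-chloro-6,8-dihydroxy-3-{(1E,3E)-4-[(2S,3R,5R)-3-hydroxy-5-methyloxolan-2-yl]buta-1,3-dien-1-yl}-1H-isochromen-1-one | C[C@@H]1C[C@@H](O)[C@H](/C=C/C=C/c2cc3c(Cl)c(O)cc(O)c3c(=O)o2)O1 | target

**Totals**
- Total step count: 13.
- Longest linear sequence: 9 steps (steps 1–6, then 11–13). The diol branch (steps 7–10) has 4 steps.

**Steps most likely to fail**

1. **Step 12.**
   - Risk: equilibration at C2 may stop short of a useful bias. The cation may also leak away irreversibly, by proton loss at C3 or by oligomerisation, during the time equilibration needs.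
   - Fallback: this route is stereospecific instead of thermodynamic and involves no free cation. It sets out from 18 and 11 and returns at 25. Alkyne 18 would be hydroborated with dicyclohexylborane and the alkenylborane exchanged with Me2Zn. The alkenylzinc would be added to 11 under catalysis by enantiopure 3-exo-morpholinoisoborneol, the antipode being chosen by the established facial model, to give the (3R)-carbinol bis(trimethylsilyl) ether F1. Citric acid work-up would give the single-epimer (3R)-triol F2. PdCl2(MeCN)2 (10 mol %, divalent palladium) in THF at 0 °C would then effect a syn-SN2' cyclisation with 1,3-chirality transfer. O5 enters at C2 on the face from which the C2' hydroxyl leaves, so (R) at C2' is translated into (S) at C2 and an E C1'=C2' bond, giving 25.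

2. **Step 11.**
   - Risk: zirconium-to-zinc exchange may be sluggish. The enal may be reduced by residual Cp2Zr(H)Cl or methylated by Me2Zn. The bis-allylic alcohol may ionise prematurely in the acidic work-up.
   - Fallback: this uses an isolated halide and an organochromium coupling instead of the one-pot relay. It sets out from 18 and returns at 21. Hydrozirconation of 18 followed by I2 would give (3R,5R,E)-1-iodo-3,5-bis(trimethylsilyloxy)hex-1-ene F3. This would be joined to 11 by Nozaki–Hiyama–Kishi coupling (CrCl2, NiCl2 cat., DMF–THF, rt), a reaction selective for aldehydes over lactones. The product is 21, which is hydrolysed to 22 as in the main route.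

3. **Step 4.**
   - Risk: the three acid-driven events may not run cleanly together. The deactivated α-keto acetal may hydrolyse incompletely, or the polar and poorly soluble aldehyde may degrade.
   - Fallback: the aldehyde level is introduced by allylic oxidation after ring formation instead of being carried as an acetal. It sets out from 3 and returns at 9. Lithiation of 3 with LiN(iPr)2 and acylation with N-methoxy-N-methylacetamide would give methyl 3-chloro-4,6-bis(methoxymethoxy)-2-(2-oxopropyl)benzoate F4. TFA would convert it into 5-chloro-6,8-dihydroxy-3-methyl-1H-isochromen-1-one F5. TIPSOTf and 2,6-lutidine would give 5-chloro-3-methyl-6,8-bis(triisopropylsilyloxy)-1H-isochromen-1-one F6. Riley oxidation of the C3 methyl group (SeO2, dioxane, reflux) would then deliver 9.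

Further compounds
F1 | step 12 | (3R)-carbinol bis(trimethylsilyl) ether, single C2' epimer of 21 | C[C@@H](O[Si](C)(C)C)C[C@@H](O[Si](C)(C)C)/C=C/[C@@H](O)/C=C/c1cc2c(Cl)c(O[Si](C(C)C)(C(C)C)C(C)C)cc(O[Si](C(C)C)(C(C)C)C(C)C)c2c(=O)o1
F2 | step 12 | (3R)-triol, single C2' epimer of 22 | C[C@@H](O)C[C@@H](O)/C=C/[C@@H](O)/C=C/c1cc2c(Cl)c(O[Si](C(C)C)(C(C)C)C(C)C)cc(O[Si](C(C)C)(C(C)C)C(C)C)c2c(=O)o1
F3 | step 11 | (3R,5R,E)-1-iodo-3,5-bis(trimethylsilyloxy)hex-1-ene | C[C@@H](O[Si](C)(C)C)C[C@@H](O[Si](C)(C)C)/C=C/I
F4 | step 4 | methyl 3-chloro-4,6-bis(methoxymethoxy)-2-(2-oxopropyl)benzoate | COC(=O)c1c(CC(C)=O)c(Cl)c(OCOC)cc1OCOC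
F5 | step 4 | 5-chloro-6,8-dihydroxy-3-methyl-1H-isochromen-1-one | Cc1cc2c(Cl)c(O)cc(O)c2c(=O)o1
F6 | step 4 | 5-chloro-3-methyl-6,8-bis(triisopropylsilyloxy)-1H-isochromen-1-one | Cc1cc2c(Cl)c(O[Si](C(C)C)(C(C)C)C(C)C)cc(O[Si](C(C)C)(C(C)C)C(C)C)c2c(=O)o1
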